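**Strategy.** The 7-oxabicyclo[2.2.1]heptane core (C1 = methyl-bearing bridgehead, C4 = CH bridgehead, C5–C6 = ethano bridge, O7) is opened across its oxolane ring O7–C1–C6–C5–C4. The C5–C6 bond and the O7–C1 bond are made together by a Lewis-acid epoxide–alkene cyclization, a formal intramolecular [3+2] addition of an oxirane C–O bond across an isopropenyl group. The precursor is an acyclic epoxy diene: a terminal oxirane (future C4, C5, O7) and an isopropenyl group (future C1, C6, 1-methyl) sit on the vicinal C3/C2 stereodiad, which is set by an enantioselective Ireland–Claisen rearrangement. Both side chains, bromochloride included, are already in place.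

Key step: step 14

Remark on locants: C1–C6 and O7 refer to the bicyclic core of the target (C2 = CH carrying the hydroxypentenyl chain, C3 = quaternary carbon).
Assumption 1: (S)-(+)-linalool (coriandrol) is taken as a commercial starting material of high enantiomeric purity.
Assumption 2: the (S,S)-bromoborane is taken as the enantiomer that leads to the (2S,3R) acid 15; if the sense of induction is the reverse, the (R,R)-reagent is used with no other change.

Step 1
Reactants: 1 (S)-linalool
Product: 2 tert-butyl{[(3S)-3,7-dimethylocta-1,6-dien-3-yl]oxy}dimethylsilane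
Conditions: TBSOTf, 2,6-lutidine, CH2Cl2, 0 °C to rt
Reagents that add atoms: tert-butyldimethylsilyl triflate, CC(C)(C)[Si](C)(C)OS(=O)(=O)C(F)(F)F
Why: Silyl etherification of the hindered tertiary allylic alcohol with the silyl triflate and a non-nucleophilic base should leave the (S) carbinol centre untouched and protected for all later steps.

Step 2
Reactants: 2 tert-butyl{[(3S)-3,7-dimethylocta-1,6-dien-3-yl]oxy}dimethylsilane
Product: 3 (4S)-4-[(tert-butyldimethylsilyl)oxy]-4-methylhex-5-enal
Conditions: O3 (1.0 equiv), pyridine, CH2Cl2, −78 °C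
Reagents that add atoms: ozone, [O-][O+]=O
Why: Chemoselective ozonolysis (pyridine-mediated reductive variant) should cleave only the electron-rich trisubstituted alkene, since the vinyl group is monosubstituted, hindered and deactivated by the allylic silyloxy group, and no stereocentre is formed.

Step 3
Reactants: 3 (4S)-4-[(tert-butyldimethylsilyl)oxy]-4-methylhex-5-enal
Product: 4 (5S)-5-[(tert-butyldimethylsilyl)oxy]-1,1,1-trichloro-5-methylhept-6-en-2-ol (both C2 epimers)
Conditions: CHCl3, DBU, 0 °C to rt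
Reagents that add atoms: chloroform, ClC(Cl)Cl
Why: Base-mediated addition of the trichloromethyl anion to the aldehyde (haloform-type carbonyl addition) should give the carbinol, whose new centre need not be controlled because it becomes a CH2 group in step 4.

Step 4
Reactants: 4 (5S)-5-[(tert-butyldimethylsilyl)oxy]-1,1,1-trichloro-5-methylhept-6-en-2-ol
Product: 5 (5S)-5-[(tert-butyldimethylsilyl)oxy]-5-methylhept-6-enoic acid
Conditions: NaBH4, NaOH, t-BuOH, 40 °C; then aqueous citric acid
Reagents that add atoms: sodium hydroxide, [Na+].[OH-]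
Why: Jocic-type reductive one-carbon homologation, in which hydride replaces the carbinol C–O bond and the CCl3 carbon ends as the carboxylate, should give the chain-extended acid under basic conditions that leave the tertiary silyl ether intact.

Step 5
Reactants: 6 geranyl acetate
Product: 7 (2E)-5-[(2R)-3,3-dimethyloxiran-2-yl]-3-methylpent-2-en-1-yl acetate
Conditions: D-fructose-derived Shi ketone (0.3 equiv), KHSO5 (as 2KHSO5·KHSO4·K2SO4), K2CO3, n-Bu4NHSO4, MeCN/dimethoxymethane/aqueous Na2B4O7 buffer, 0 °C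
Reagents that add atoms: potassium peroxymonosulfate, [K+].[O-]S(=O)(=O)OO
Why: Shi epoxidation by the ketone-derived chiral dioxirane should oxidise only the 6,7-alkene (the 2,3-alkene is deactivated by the allylic acetate) through the spiro transition state that gives the (6R) epoxide.

Step 6
Reactants: 7 (2E)-5-[(2R)-3,3-dimethyloxiran-2-yl]-3-methylpent-2-en-1-yl acetate
Product: 8 (2E,6R)-7-bromo-6-hydroxy-3,7-dimethyloct-2-en-1-yl acetate
Conditions: MgBr2·OEt2, Et2O, −20 °C; aqueous work-up
Reagents that add atoms: magnesium bromide, [Mg+2].[Br-].[Br-]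
Why: Lewis-acid-assisted Markovnikov ring opening of the trisubstituted epoxide should deliver bromide to the tertiary carbon, so that the C6–O bond and the (6R) configuration are retained.

Step 7
Reactants: 8 (2E,6R)-7-bromo-6-hydroxy-3,7-dimethyloct-2-en-1-yl acetate
Product: 11 (2E,6S)-6-bromo-7-chloro-3,7-dimethyloct-2-en-1-yl acetate, via secondary triflate 9 (not isolated), via bromonium ion 10 (not isolated)
Conditions: (CF3SO2)2O, 2,6-lutidine, CH2Cl2, −78 °C; then n-Bu4NCl, −78 to 0 °C
Reagents that add atoms: tetrabutylammonium chloride, CCCC[N+](CCCC)(CCCC)CCCC.[Cl-]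
Why: Triflation followed by neighbouring-group participation of the tertiary bromine should expel triflate with inversion at C6 and give a bromonium ion that chloride opens at the tertiary carbon (stereospecific 1,2-bromine shift), which sets the (6S) C–Br centre and the tertiary chloride together.

Step 8
Reactants: 11 (2E,6S)-6-bromo-7-chloro-3,7-dimethyloct-2-en-1-yl acetate
Product: 12 (2E,6S)-6-bromo-7-chloro-3,7-dimethyloct-2-en-1-ol
Conditions: K2CO3 (0.2 equiv), MeOH, 0 °C
Reagents that add atoms: none
Why: Carbonate-catalysed transesterification (methanolysis) of the allylic acetate should free the primary alcohol under conditions too mild to eliminate the hindered secondary bromide.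

Step 9
Reactants: 5 (5S)-5-[(tert-butyldimethylsilyl)oxy]-5-methylhept-6-enoic acid; 12 (2E,6S)-6-bromo-7-chloro-3,7-dimethyloct-2-en-1-ol
Product: 13 (2E,6S)-6-bromo-7-chloro-3,7-dimethyloct-2-en-1-yl (5S)-5-[(tert-butyldimethylsilyl)oxy]-5-methylhept-6-enoate
Conditions: DCC, DMAP (cat.), CH2Cl2, 0 °C to rt
Reagents that add atoms: none
Why: Steglich esterification (carbodiimide activation with acyl-transfer catalysis) should join the two fragments under neutral conditions without touching the halides, the silyl ether or the alkene geometry.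

Step 10
Reactants: 13 (2E,6S)-6-bromo-7-chloro-3,7-dimethyloct-2-en-1-yl (5S)-5-[(tert-butyldimethylsilyl)oxy]-5-methylhept-6-enoate
Product: 15 (2S,3R)-3-[(3S)-3-bromo-4-chloro-4-methylpentyl]-2-{(3S)-3-[(tert-butyldimethylsilyl)oxy]-3-methylpent-4-en-1-yl}-3-methylpent-4-enoic acid, via boron ketene acetal 14 (not isolated)
Conditions: (4S,5S)-2-bromo-1,3-bis{[3,5-bis(trifluoromethyl)phenyl]sulfonyl}-4,5-diphenyl-1,3,2-diazaborolidine (1.2 equiv), i-Pr2NEt, CH2Cl2, −78 °C, then −20 to 4 °C; aqueous work-up
Reagents that add atoms: none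
Why: Enantioselective Ireland–Claisen rearrangement: soft enolisation with the C2-symmetric bromoborane and the hindered amine should give ketene acetal 14 with the alkyl chain cis to O–B, and its chair transition state with the (E)-allyl unit (methyl axial, both chains equatorial) sets the relative configuration of the new tertiary and quaternary centres while the chiral sulfonamide ligand on boron selects the face, so that the (2S,3R) acid results.

Step 11
Reactants: 15 (2S,3R)-3-[(3S)-3-bromo-4-chloro-4-methylpentyl]-2-{(3S)-3-[(tert-butyldimethylsilyl)oxy]-3-methylpent-4-en-1-yl}-3-methylpent-4-enoic acid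
Product: 16 (3S,4S,5S)-4-[(3S)-3-bromo-4-chloro-4-methylpentyl]-3-{(3S)-3-[(tert-butyldimethylsilyl)oxy]-3-methylpent-4-en-1-yl}-5-(iodomethyl)-4-methyloxolan-2-one
Conditions: I2, NaHCO3, MeCN, 0 °C, dark
Reagents that add atoms: iodine, II
Why: Iodolactonisation (5-exo capture of the iodonium ion by the carboxylate) should place the iodomethyl group cis to the C3 substituent of the lactone, because the envelope transition state keeps the two 1,3-related groups pseudo-equatorial and puts the new group next to the methyl rather than the longer chain of the quaternary carbon, and this sets the (5S) C–O centre that becomes the CH bridgehead.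

Step 12
Reactants: 16 (3S,4S,5S)-4-[(3S)-3-bromo-4-chloro-4-methylpentyl]-3-{(3S)-3-[(tert-butyldimethylsilyl)oxy]-3-methylpent-4-en-1-yl}-5-(iodomethyl)-4-methyloxolan-2-one
Product: 18 (3S,4S,7S)-7-bromo-8-chloro-4,8-dimethyl-4-[(2S)-oxiran-2-yl]-3-{(3S)-3-[(tert-butyldimethylsilyl)oxy]-3-methylpent-4-en-1-yl}nonan-2-one, via lithium lactolate 17 (not isolated)
Conditions: MeLi (1.05 equiv), THF, −78 °C; then warm to 0 °C
Reagents that add atoms: methyllithium, [Li]C
Why: Carbonyl addition of methyllithium should stop at lactolate 17, which on warming ring-opens and displaces the neighbouring iodide in a 3-exo-tet Williamson closure, so that the former lactone oxygen becomes the oxirane oxygen with retention at the carbinol carbon and the acyl carbon becomes the methyl ketone.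

Step 13
Reactants: 18 (3S,4S,7S)-7-bromo-8-chloro-4,8-dimethyl-4-[(2S)-oxiran-2-yl]-3-{(3S)-3-[(tert-butyldimethylsilyl)oxy]-3-methylpent-4-en-1-yl}nonan-2-one
Product: 19 tert-butyl({(3S,6R,7S,10S)-10-bromo-11-chloro-3,7,11-trimethyl-7-[(2S)-oxiran-2-yl]-6-(prop-1-en-2-yl)dodec-1-en-3-yl}oxy)dimethylsilane
Conditions: Ph3PCH3Br, KN(SiMe3)2, THF, 0 °C; then 18, 0 °C to rt
Reagents that add atoms: methyltriphenylphosphonium bromide, C[P+](c1ccccc1)(c1ccccc1)c1ccccc1.[Br-]
Why: Wittig methylenation with the non-stabilised ylide should turn the methyl ketone into the isopropenyl group, any enolisation being confined to the methyl side so that the adjacent tertiary stereocentre is not epimerised.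

Step 14
Reactants: 19 tert-butyl({(3S,6R,7S,10S)-10-bromo-11-chloro-3,7,11-trimethyl-7-[(2S)-oxiran-2-yl]-6-(prop-1-en-2-yl)dodec-1-en-3-yl}oxy)dimethylsilane
Product: 21 tert-butyl({(3S)-5-[(1S,2S,3S,4R)-3-[(3S)-3-bromo-4-chloro-4-methylpentyl]-1,3-dimethyl-7-oxabicyclo[2.2.1]heptan-2-yl]-3-methylpent-1-en-3-yl}oxy)dimethylsilane, via cyclohexyl cation 20 (not isolated)
Conditions: BF3·OEt2 (0.5 equiv), CH2Cl2, −78 °C; Et3N quench
Reagents that add atoms: none
Why: BF3 coordination activates the terminal oxirane, the isopropenyl CH2 terminus attacks the oxirane CH2 carbon in an SN2-like way (new C5–C6 bond) to give the tertiary cyclohexyl cation 20, and the boron-bound alkoxide on C4 collapses onto cationic C1 (new O7–C1 bond) with release of BF3. The closest known reaction type is the Lewis-acid epoxide-initiated cation–olefin cyclisation with internal alkoxide termination, by which epoxy 1,5-dienes give 7-oxabicyclo[2.2.1]heptanes. The carbocycle closes 6-endo-trig at the alkene and endo at the oxirane (both oxirane carbons end in the six-membered ring), and the two oxolane rings close together by transannular 1,4-capture of the trigonal cation by oxygen (5-exo-type). C1 is the only new stereocentre and is dictated by the oxirane carbinol carbon (future C4, set in step 11), because the one-atom bridge can only span the ring cis, while C2, C3 and C4 are carried through unchanged. The step needs regioselectivity at the oxirane (CH2, not CH) and at the alkene (Markovnikov), secured by the six- versus five-membered ring choice, the neopentyl shielding of the oxirane CH carbon and the tertiary cation. It also needs chemoselectivity, secured because the only other alkene is the poorly nucleophilic vinyl group (the trisubstituted alkene is already the bromochloride) and because non-halophilic BF3 at −78 °C should leave the tertiary chloride and the silyl ether alone.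

Step 15
Reactants: 21 tert-butyl({(3S)-5-[(1S,2S,3S,4R)-3-[(3S)-3-bromo-4-chloro-4-methylpentyl]-1,3-dimethyl-7-oxabicyclo[2.2.1]heptan-2-yl]-3-methylpent-1-en-3-yl}oxy)dimethylsilane
Product: 22 (3S)-5-[(1S,2S,3S,4R)-3-[(3S)-3-bromo-4-chloro-4-methylpentyl]-1,3-dimethyl-7-oxabicyclo[2.2.1]heptan-2-yl]-3-methylpent-1-en-3-ol (CNP0297543.1)
Conditions: HF·pyridine, pyridine, THF, 0 °C to rt
Reagents that add atoms: none
Why: Fluoride-mediated desilylation under buffered, non-basic conditions should release the tertiary allylic alcohol without E2 loss of HBr and without ionising the allylic carbinol, giving the target.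

**Compound list**

1 | (S)-linalool, (3S)-3,7-dimethylocta-1,6-dien-3-ol | C=C[C@@](C)(O)CCC=C(C)C | starting material
2 | tert-butyl{[(3S)-3,7-dimethylocta-1,6-dien-3-yl]oxy}dimethylsilane | C=C[C@@](C)(O[Si](C)(C)C(C)(C)C)CCC=C(C)C | intermediate
3 | (4S)-4-[(tert-butyldimethylsilyl)oxy]-4-methylhex-5-enal | C=C[C@@](C)(O[Si](C)(C)C(C)(C)C)CCC=O | intermediate
4 | (5S)-5-[(tert-butyldimethylsilyl)oxy]-1,1,1-trichloro-5-methylhept-6-en-2-ol (both C2 epimers) | C=C[C@@](C)(O[Si](C)(C)C(C)(C)C)CCC(O)C(Cl)(Cl)Cl | intermediate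
5 | (5S)-5-[(tert-butyldimethylsilyl)oxy]-5-methylhept-6-enoic acid | C=C[C@@](C)(O[Si](C)(C)C(C)(C)C)CCCC(=O)O | intermediate
6 | geranyl acetate, (2E)-3,7-dimethylocta-2,6-dien-1-yl acetate | CC(C)=CCC/C(C)=C/COC(C)=O | starting material
7 | (2E)-5-[(2R)-3,3-dimethyloxiran-2-yl]-3-methylpent-2-en-1-yl acetate | CC1(C)O[C@@H]1CC/C(C)=C/COC(C)=O | intermediate
8 | (2E,6R)-7-bromo-6-hydroxy-3,7-dimethyloct-2-en-1-yl acetate | CC(C)(Br)[C@H](O)CC/C(C)=C/COC(C)=O | intermediate
9 | (2E,6R)-7-bromo-3,7-dimethyl-6-[(trifluoromethylsulfonyl)oxy]oct-2-en-1-yl acetate | CC(C)(Br)[C@H](OS(=O)(=O)C(F)(F)F)CC/C(C)=C/COC(C)=O | intermediate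
10 | (3S)-3-[(3E)-5-acetoxy-3-methylpent-3-en-1-yl]-2,2-dimethylbromiranium ion | CC1(C)[Br+][C@H]1CC/C(C)=C/COC(C)=O | intermediate
11 | (2E,6S)-6-bromo-7-chloro-3,7-dimethyloct-2-en-1-yl acetate | CC(C)(Cl)[C@@H](Br)CC/C(C)=C/COC(C)=O | intermediate
12 | (2E,6S)-6-bromo-7-chloro-3,7-dimethyloct-2-en-1-ol | CC(C)(Cl)[C@@H](Br)CC/C(C)=C/CO | intermediate
13 | (2E,6S)-6-bromo-7-chloro-3,7-dimethyloct-2-en-1-yl (5S)-5-[(tert-butyldimethylsilyl)oxy]-5-methylhept-6-enoate | C=C[C@@](C)(O[Si](C)(C)C(C)(C)C)CCCC(=O)OC/C=C(\C)CC[C@H](Br)C(C)(C)Cl | intermediate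
14 | boron ketene acetal of 13, alkyl chain cis to O–B, boron held in the (4S,5S)-1,3-bis(arylsulfonyl)-4,5-diphenyl-1,3,2-diazaborolidine | C=C[C@@](C)(O[Si](C)(C)C(C)(C)C)CC/C=C(\OB1N(S(=O)(=O)c2cc(C(F)(F)F)cc(C(F)(F)F)c2)[C@@H](c2ccccc2)[C@H](c2ccccc2)N1S(=O)(=O)c1cc(C(F)(F)F)cc(C(F)(F)F)c1)OC/C=C(\C)CC[C@H](Br)C(C)(C)Cl | intermediate
15 | (2S,3R)-3-[(3S)-3-bromo-4-chloro-4-methylpentyl]-2-{(3S)-3-[(tert-butyldimethylsilyl)oxy]-3-methylpent-4-en-1-yl}-3-methylpent-4-enoic acid | C=C[C@@](C)(O[Si](C)(C)C(C)(C)C)CC[C@H](C(=O)O)[C@](C)(CC[C@H](Br)C(C)(C)Cl)C=C | intermediate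
16 | (3S,4S,5S)-4-[(3S)-3-bromo-4-chloro-4-methylpentyl]-3-{(3S)-3-[(tert-butyldimethylsilyl)oxy]-3-methylpent-4-en-1-yl}-5-(iodomethyl)-4-methyloxolan-2-one | C=C[C@@](C)(O[Si](C)(C)C(C)(C)C)CC[C@H]1[C@](C)(CC[C@H](Br)C(C)(C)Cl)[C@@H](CI)OC1=O | intermediate
17 | lithium lactolate, methyllithium adduct of 16 at the lactone carbonyl (new hemiketal centre undefined) | C=C[C@@](C)(O[Si](C)(C)C(C)(C)C)CC[C@H]1[C@](C)(CC[C@H](Br)C(C)(C)Cl)[C@@H](CI)OC1(C)[O-].[Li+] | intermediate
18 | (3S,4S,7S)-7-bromo-8-chloro-4,8-dimethyl-4-[(2S)-oxiran-2-yl]-3-{(3S)-3-[(tert-butyldimethylsilyl)oxy]-3-methylpent-4-en-1-yl}nonan-2-one | C=C[C@@](C)(O[Si](C)(C)C(C)(C)C)CC[C@H](C(C)=O)[C@](C)(CC[C@H](Br)C(C)(C)Cl)[C@H]1CO1 | intermediate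
19 | tert-butyl({(3S,6R,7S,10S)-10-bromo-11-chloro-3,7,11-trimethyl-7-[(2S)-oxiran-2-yl]-6-(prop-1-en-2-yl)dodec-1-en-3-yl}oxy)dimethylsilane | C=C[C@@](C)(O[Si](C)(C)C(C)(C)C)CC[C@H](C(C)=C)[C@](C)(CC[C@H](Br)C(C)(C)Cl)[C@H]1CO1 | intermediate
20 | tertiary cyclohexyl cation with a trifluoroborate-bound alkoxide on the 1,4-related carbon | C=C[C@@](C)(O[Si](C)(C)C(C)(C)C)CC[C@H]1[C@](C)(CC[C@H](Br)C(C)(C)Cl)[C@H](O[B-](F)(F)F)CC[C+]1C | intermediate
21 | tert-butyl({(3S)-5-[(1S,2S,3S,4R)-3-[(3S)-3-bromo-4-chloro-4-methylpentyl]-1,3-dimethyl-7-oxabicyclo[2.2.1]heptan-2-yl]-3-methylpent-1-en-3-yl}oxy)dimethylsilane | C=C[C@@](C)(O[Si](C)(C)C(C)(C)C)CC[C@H]1[C@](C)(CC[C@H](Br)C(C)(C)Cl)[C@H]2CC[C@]1(C)O2 | intermediate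
22 | (3S)-5-[(1S,2S,3S,4R)-3-[(3S)-3-bromo-4-chloro-4-methylpentyl]-1,3-dimethyl-7-oxabicyclo[2.2.1]heptan-2-yl]-3-methylpent-1-en-3-ol | C=C[C@@](C)(O)CC[C@H]1[C@](C)(CC[C@H](Br)C(C)(C)Cl)[C@H]2CC[C@]1(C)O2 | target

**Step count.** Total steps: 15. Longest linear sequence: 11 steps (steps 1–4 then 9–15; the branch through steps 5–8 is equally long).

**Three steps most likely to fail**

Step 14 (key step). The activated oxirane may rearrange by a 1,2-hydride or alkyl shift before the alkene attacks. The cation may lose a proton instead of being captured by oxygen. The Lewis acid may also ionise the tertiary chloride or the allylic silyl ether. The fallback replaces the cationic cyclisation by a radical–polar relay and sets out from 19. LiI with AcOH in THF should open the oxirane at its CH2 carbon to give the iodohydrin F1. Et3B with air in benzene should then start an iodine-atom-transfer 6-endo radical cyclisation onto the isopropenyl group, giving the tertiary iodide F2. Solvolysis of F2 in (CF3)2CHOH with 2,6-lutidine should let the ring hydroxyl capture the tertiary cation, and the route is rejoined at 21.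

Step 11. Facial selectivity in the capture of the iodonium ion may be poor, so that the lactone epimeric at the new C–O centre forms as a co-product or even as the main product. The fallback makes the sequence stereoconvergent by inversion instead of relying on selectivity, and sets out from 15. The epimeric iodolactone F3 is taken separately through the methyllithium step to the epimeric epoxy ketone F4. Acetolysis at the oxirane CH2 carbon (CsOAc, AcOH, DMF) should give the hydroxy acetate F5, and MsCl with Et3N gives the mesylate F6. K2CO3 in MeOH then cleaves the acetate, and the freed primary alkoxide closes the oxirane with Walden inversion at the carbinol carbon. The two epimer streams merge at 18.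

Step 7. The bromonium ion or the tertiary bromide of 8 may lose a proton (allylic bromide and isopropenyl by-products), or the triflate may be displaced without bromine participation. Either process would erode the regio- and stereochemical relay. The fallback reverses the order of halide entry and sets out from 7. Li2NiBr4 in THF should open the epoxide by SN2 attack at the secondary carbon with inversion, giving the bromohydrin F7 with bromine already on C6. SOCl2 with pyridine should then convert the tertiary alcohol into the tertiary chloride through the same bromonium ion with retention at C6, and the route is rejoined at 11.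

Further compounds
F1 | step 14 | tert-butyl({(3S,6R,7S,10S)-10-bromo-11-chloro-7-[(1S)-1-hydroxy-2-iodoethyl]-3,7,11-trimethyl-6-(prop-1-en-2-yl)dodec-1-en-3-yl}oxy)dimethylsilane | C=C[C@@](C)(O[Si](C)(C)C(C)(C)C)CC[C@H](C(C)=C)[C@](C)(CC[C@H](Br)C(C)(C)Cl)[C@H](O)CI
F2 | step 14 | (1R,2S,3S)-2-[(3S)-3-bromo-4-chloro-4-methylpentyl]-3-{(3S)-3-[(tert-butyldimethylsilyl)oxy]-3-methylpent-4-en-1-yl}-4-iodo-2,4-dimethylcyclohexan-1-ol (both C4 epimers) | C=C[C@@](C)(O[Si](C)(C)C(C)(C)C)CC[C@H]1[C@](C)(CC[C@H](Br)C(C)(C)Cl)[C@H](O)CCC1(C)I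
F3 | step 11 | (3S,4S,5R)-4-[(3S)-3-bromo-4-chloro-4-methylpentyl]-3-{(3S)-3-[(tert-butyldimethylsilyl)oxy]-3-methylpent-4-en-1-yl}-5-(iodomethyl)-4-methyloxolan-2-one | C=C[C@@](C)(O[Si](C)(C)C(C)(C)C)CC[C@H]1[C@](C)(CC[C@H](Br)C(C)(C)Cl)[C@H](CI)OC1=O
F4 | step 11 | (3S,4S,7S)-7-bromo-8-chloro-4,8-dimethyl-4-[(2R)-oxiran-2-yl]-3-{(3S)-3-[(tert-butyldimethylsilyl)oxy]-3-methylpent-4-en-1-yl}nonan-2-one | C=C[C@@](C)(O[Si](C)(C)C(C)(C)C)CC[C@H](C(C)=O)[C@](C)(CC[C@H](Br)C(C)(C)Cl)[C@@H]1CO1
F5 | step 11 | (3S,4S,7S)-4-[(1R)-2-acetoxy-1-hydroxyethyl]-7-bromo-8-chloro-4,8-dimethyl-3-{(3S)-3-[(tert-butyldimethylsilyl)oxy]-3-methylpent-4-en-1-yl}nonan-2-one | C=C[C@@](C)(O[Si](C)(C)C(C)(C)C)CC[C@H](C(C)=O)[C@](C)(CC[C@H](Br)C(C)(C)Cl)[C@@H](O)COC(C)=O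
F6 | step 11 | (3S,4S,7S)-4-[(1R)-2-acetoxy-1-(methylsulfonyloxy)ethyl]-7-bromo-8-chloro-4,8-dimethyl-3-{(3S)-3-[(tert-butyldimethylsilyl)oxy]-3-methylpent-4-en-1-yl}nonan-2-one | C=C[C@@](C)(O[Si](C)(C)C(C)(C)C)CC[C@H](C(C)=O)[C@](C)(CC[C@H](Br)C(C)(C)Cl)[C@@H](OS(C)(=O)=O)COC(C)=O
F7 | step 7 | (2E,6S)-6-bromo-7-hydroxy-3,7-dimethyloct-2-en-1-yl acetate | CC(C)(O)[C@@H](Br)CC/C(C)=C/COC(C)=O
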